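**Plan**
1. Retrosynthesis: the O–silyl and O–benzyl bonds are cut last. Eriodictyol C2–C3 is cut next, which opens ring C to an α-aryl-α-diazoketone whose ring A carries one 3,4-bis(benzyloxy)benzyl ether. The parent deoxybenzoin is cut at its aryl–C(=O) bond into an aryl Grignard reagent and an arylacetaldehyde.
2. The taxifolin unit is cut at O1–C2 (epoxide opening) and Cα–Cβ (aldol); its C8 side arm goes back to an allyl group placed by a Claisen rearrangement.
3. Forward order: taxifolin ring C is closed first on a C8-allyl phloroacetophenone, the allyl group becomes the deoxybenzoin arm, and eriodictyol ring C is closed last by carbene C–H insertion; two deprotections finish.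
4. Enabling feature: eriodictyol C2 is a benzylic, oxygen-bearing carbon six atoms from C3 along C3–C4–C4a–C8a–O1–C2, so a rhodium carbene at C3 can insert into the OCH2–aryl C–H bond of a ring A benzyl ether and close ring C.
5. Stereochemistry: taxifolin C2/C3 come from a poly-L-leucine epoxidation and invertive epoxide opening; eriodictyol C2 from the chiral dirhodium catalyst; eriodictyol C3 by equilibration to trans.
6. The C3→C8 linkage is fixed by the ortho-Claisen step. The taxifolin unit is built before the key step because chalcone chemistry under base afterwards would open the new flavanone and scramble its C2.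

Key step: step 17

Abbreviations: Bn = benzyl; MOM = methoxymethyl; TBS = tert-butyldimethylsilyl; DBB = 3,4-bis(benzyloxy)benzyl; DIAD = diisopropyl azodicarboxylate; NIS = N-iodosuccinimide.
Assumption: Rh2(S-PTTL)4 is taken to give the 2R configuration at the new C2. If the sense is opposite, the mirror-image complex Rh2(R-PTTL)4 is used; in either case the C2 epimer is a diastereomer removable by chromatography.

**Step 1**
Reactants: 1 2,4,6-trihydroxyacetophenone
Product: 2 1-[2,6-dihydroxy-4-(methoxymethoxy)phenyl]ethanone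
Conditions: MOMCl (1.0 equiv), iPr2NEt, CH2Cl2, 0 °C
Reagents that add atoms: chloromethyl methyl ether COCCl
Why: Williamson-type O-alkylation in which the 4-OH, the only phenol not hydrogen-bonded to the acetyl group and the most acidic one, should react first.

**Step 2**
Reactants: 2 1-[2,6-dihydroxy-4-(methoxymethoxy)phenyl]ethanone
Product: 3 1-[2-(benzyloxy)-6-hydroxy-4-(methoxymethoxy)phenyl]ethanone
Conditions: BnBr (1.05 equiv), K2CO3, acetone, reflux
Reagents that add atoms: benzyl bromide BrCc1ccccc1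
Why: Williamson ether synthesis on one of two equivalent chelated phenols; the remaining phenol is held in a strong hydrogen bond to the ketone and should resist a second alkylation under these conditions.

**Step 3**
Reactants: 3 1-[2-(benzyloxy)-6-hydroxy-4-(methoxymethoxy)phenyl]ethanone
Product: 4 1-[2-(allyloxy)-6-(benzyloxy)-4-(methoxymethoxy)phenyl]ethanone
Conditions: allyl bromide, K2CO3, DMF, 60 °C
Reagents that add atoms: allyl bromide C=CCBr
Why: Williamson etherification under more forcing conditions, which are needed to alkylate the last, chelated phenol.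

**Step 4**
Reactants: 4 1-[2-(allyloxy)-6-(benzyloxy)-4-(methoxymethoxy)phenyl]ethanone
Product: 5 1-[3-allyl-6-(benzyloxy)-2-hydroxy-4-(methoxymethoxy)phenyl]ethanone
Conditions: N,N-diethylaniline, 190 °C
Reagents that add atoms: none
Why: Aromatic Claisen rearrangement, a [3,3] shift that delivers the allyl group to the only free ortho carbon (C3) and regenerates the phenol between the acetyl and allyl groups, which later decides the C8 linkage.

**Step 5**
Reactants: 5 1-[3-allyl-6-(benzyloxy)-2-hydroxy-4-(methoxymethoxy)phenyl]ethanone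
Product: 6 1-[3-allyl-6-(benzyloxy)-2,4-bis(methoxymethoxy)phenyl]ethanone
Conditions: NaH, MOMCl, DMF, 0 °C to rt
Reagents that add atoms: chloromethyl methyl ether COCCl
Why: Williamson etherification of the hindered chelated phenol through its sodium phenoxide; masking this oxygen prevents premature flavanone or aurone formation in the next two steps.

**Step 6**
Reactants: 6 1-[3-allyl-6-(benzyloxy)-2,4-bis(methoxymethoxy)phenyl]ethanone; 7 3,4-bis(benzyloxy)benzaldehyde
Product: 9 (E)-1-[3-allyl-6-(benzyloxy)-2,4-bis(methoxymethoxy)phenyl]-3-[3,4-bis(benzyloxy)phenyl]prop-2-en-1-one, via aldol adduct 8 (not isolated)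
Conditions: KOH, EtOH/THF, rt
Reagents that add atoms: none
Why: Claisen–Schmidt condensation of a fully O-protected methyl ketone with a non-enolisable aldehyde; E1cB dehydration of the aldol should give the (E)-enone, and the acetal and benzyl ethers and the isolated allyl group tolerate hydroxide at room temperature.

**Step 7**
Reactants: 9 (E)-chalcone
Product: 10 [(2R,3S)-3-[3,4-bis(benzyloxy)phenyl]oxiran-2-yl][3-allyl-6-(benzyloxy)-2,4-bis(methoxymethoxy)phenyl]methanone
Conditions: poly-L-leucine, urea–H2O2, DBU, THF, rt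
Reagents that add atoms: urea–hydrogen peroxide NC(N)=O.OO
Why: Juliá–Colonna epoxidation, a Weitz–Scheffer hydroperoxide addition inside the helical peptide, in which poly-L-leucine should direct oxygen to the enone face that gives the (αR,βS)-epoxide; the nucleophilic oxidant leaves the isolated allyl group alone.

**Step 8**
Reactants: 10 (αR,βS)-epoxy ketone
Product: 12 (2R,3R)-8-allyl-5-(benzyloxy)-2-[3,4-bis(benzyloxy)phenyl]-3,7-dihydroxychroman-4-one, via bis-phenol epoxide 11 (not isolated)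
Conditions: HCl, MeOH/THF, 50 °C
Reagents that add atoms: none
Why: Acidic acetal cleavage of both MOM ethers, then 6-endo epoxide opening by the freed 2'-phenol at the benzylic carbon with inversion, should give the 2,3-trans (2R,3R) dihydroflavonol; the acid-stable 5-O-benzyl ether blocks the other ortho oxygen, so the allyl group can only end up at C8.

**Step 9**
Reactants: 12 (2R,3R)-8-allyl-dihydroflavonol diol
Product: 13 (2R,3R)-8-allyl-5-(benzyloxy)-2-[3,4-bis(benzyloxy)phenyl]-3,7-bis(tert-butyldimethylsilyloxy)chroman-4-one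
Conditions: TBSOTf, 2,6-lutidine, CH2Cl2, 0 °C
Reagents that add atoms: tert-butyldimethylsilyl trifluoromethanesulfonate CC(C)(C)[Si](C)(C)OS(=O)(=O)C(F)(F)F
Why: Silylation of the phenol and the secondary alcohol with a base too weak to epimerise C2/C3; the 7-oxygen, later ortho to the carbene-bearing carbon, thereby carries a group with no C–H bond α to oxygen.

**Step 10**
Reactants: 13 bis-TBS 8-allyl-dihydroflavonol
Product: 15 2-[(2R,3R)-5-(benzyloxy)-2-[3,4-bis(benzyloxy)phenyl]-3,7-bis(tert-butyldimethylsilyloxy)-4-oxochroman-8-yl]acetaldehyde, via diol 14 (not isolated)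
Conditions: OsO4 (cat.), NaIO4, 2,6-lutidine, dioxane/H2O, rt
Reagents that add atoms: osmium tetroxide O=[Os](=O)(=O)=O; sodium periodate [Na+].[O-]I(=O)(=O)=O
Why: Lemieux–Johnson cleavage (dihydroxylation, then glycol cleavage) of the only alkene in the molecule should give the arylacetaldehyde, which is used at once.

**Step 11**
Reactants: 16 phloroglucinol
Product: 17 3,5-bis(tert-butyldimethylsilyloxy)phenol
Conditions: TBSOTf (2.0 equiv, slow addition), 2,6-lutidine, THF/CH2Cl2, −78 to 0 °C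
Reagents that add atoms: tert-butyldimethylsilyl trifluoromethanesulfonate CC(C)(C)[Si](C)(C)OS(=O)(=O)C(F)(F)F
Why: O-silylation of two of the three equivalent phenols under stoichiometric control, with the mono- and tris-silyl ethers removed by chromatography; the two silyl ethers become the ring A oxygen substituents that carry no C–H bond α to oxygen.

**Step 12**
Reactants: 17 3,5-bis(tert-butyldimethylsilyloxy)phenol; 18 3,4-bis(benzyloxy)benzyl alcohol
Product: 19 1-{[3,4-bis(benzyloxy)benzyl]oxy}-3,5-bis(tert-butyldimethylsilyloxy)benzene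
Conditions: PPh3, DIAD, THF, 0 °C to rt
Reagents that add atoms: none
Why: Mitsunobu etherification of the one free phenol with the primary benzylic alcohol under neutral conditions, which avoids the carbonate bases that could make aryl silyl ethers migrate or cleave.

**Step 13**
Reactants: 19 1-{[3,4-bis(benzyloxy)benzyl]oxy}-3,5-bis(tert-butyldimethylsilyloxy)benzene
Product: 20 1-{[3,4-bis(benzyloxy)benzyl]oxy}-2-iodo-3,5-bis(tert-butyldimethylsilyloxy)benzene
Conditions: NIS (1.0 equiv), CH2Cl2, −20 to 0 °C, dark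
Reagents that add atoms: N-iodosuccinimide O=C1CCC(=O)N1I
Why: Electrophilic aromatic iodination of the phloroglucinol-type ring, which is far more nucleophilic than the catechol-type ring of the DBB group; the two equivalent positions between the DBB ether and a silyl ether should be favoured, statistically and sterically, over the position flanked by two bulky silyl ethers, and the minor regioisomer is removed by chromatography.

**Step 14**
Reactants: 20 aryl iodide; 15 arylacetaldehyde
Product: 22 (2R,3R)-5-(benzyloxy)-2-[3,4-bis(benzyloxy)phenyl]-3,7-bis(TBS-oxy)-8-{2-[2-(DBB-oxy)-4,6-bis(TBS-oxy)phenyl]-2-hydroxyethyl}chroman-4-one (both carbinol epimers), via aryl Grignard reagent 21 (not isolated)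
Conditions: iPrMgCl·LiCl, THF, −20 to 0 °C; then 15, THF, −40 to 0 °C; aq. NH4Cl
Reagents that add atoms: none
Why: Iodine–magnesium exchange followed by 1,2-addition of the aryl Grignard reagent to the aldehyde, which is far more electrophilic than the hindered, donor-conjugated C4 ketone; magnesium is chosen over lithium because an ortho-silyloxy aryllithium is prone to a 1,3 oxygen-to-carbon silyl shift, and the carbinol configuration is irrelevant because it is oxidised next.

**Step 15**
Reactants: 22 secondary alcohol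
Product: 23 (2R,3R)-5-(benzyloxy)-2-[3,4-bis(benzyloxy)phenyl]-3,7-bis(TBS-oxy)-8-{2-[2-(DBB-oxy)-4,6-bis(TBS-oxy)phenyl]-2-oxoethyl}chroman-4-one
Conditions: Dess–Martin periodinane, NaHCO3, CH2Cl2, rt
Reagents that add atoms: none
Why: Dess–Martin oxidation of the secondary benzylic alcohol to the deoxybenzoin under buffered, near-neutral conditions that spare silyl and benzyl ethers and the dihydroflavonol.

**Step 16**
Reactants: 23 deoxybenzoin
Product: 24 (2R,3R)-5-(benzyloxy)-2-[3,4-bis(benzyloxy)phenyl]-3,7-bis(TBS-oxy)-8-{1-diazo-2-[2-(DBB-oxy)-4,6-bis(TBS-oxy)phenyl]-2-oxoethyl}chroman-4-one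
Conditions: p-ABSA, DBU, anhydrous MeCN/CH2Cl2, 0 °C to rt
Reagents that add atoms: 4-acetamidobenzenesulfonyl azide CC(=O)Nc1ccc(cc1)S(=O)(=O)N=[N+]=[N-]
Why: Regitz diazo transfer to the methylene activated by both the ketone and the aryl group, the only position acidic enough for DBU; the taxifolin C3–H is several pK units less acidic and should stay untouched, and water is excluded so that DBU does not cleave the aryl silyl ethers.

**Step 17**
Reactants: 24 α-aryl-α-diazoketone
Product: 26 (2R,3R)-5-(benzyloxy)-2-[3,4-bis(benzyloxy)phenyl]-8-[(2R,3S)-2-[3,4-bis(benzyloxy)phenyl]-5,7-bis(TBS-oxy)-4-oxochroman-3-yl]-3,7-bis(TBS-oxy)chroman-4-one, via cis-flavanone 25 (not isolated)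
Conditions: Rh2(S-PTTL)4 [dirhodium tetrakis(N-phthaloyl-(S)-tert-leucinate)] (2 mol %), toluene, 0 °C to rt, slow addition of 24; then Et3N, rt
Reagents that add atoms: none
Why: Rh2(S-PTTL)4 (divalent rhodium) expels N2 from 24 to give a donor–acceptor rhodium carbene at the future C3, which inserts through a concerted, asynchronous, hydride-transfer-like transition state into one C–H bond of the aryl-O–CH2–aryl group on ring A and so forms C2–C3. The closest known reaction type is the dirhodium carboxylate-catalysed intramolecular C–H insertion of 2-alkoxyaryl α-diazoketones to 2-substituted chroman-4-ones, applied here to a diazoketone whose diazo carbon also carries an aryl group. Ring C closes as a six-membered ring by 1,6-insertion along C3–C4–C4a–C8a–O1–C2, and a five-membered closure on this side is impossible because the fifth atom is the ether oxygen. C2 is set by the chiral tert-leucinate ligand shell, which selects one of the two benzylic hydrogens; C3 forms cis first and is then equilibrated by Et3N through the enol to the more stable trans (2R,3S) arrangement without touching C2. The step needs site selectivity and chemoselectivity, and the substrate secures both: the DBB methylene is the only C–H bond α to oxygen within reach, because the other ortho oxygen of ring A and the oxygen next to the carbene-bearing carbon on the taxifolin ring are silyl ethers, the taxifolin C2–H could react only by forming a bridged ring through an aromatic carbon, and every other benzyl ether is too far away. Because the taxifolin unit is already one enantiomer, any wrong C2 epimer is a diastereomer and should be removable by chromatography.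

**Step 18**
Reactants: 26 protected biflavanone
Product: 27 (2R,3R)-5-(benzyloxy)-2-[3,4-bis(benzyloxy)phenyl]-8-[(2R,3S)-2-[3,4-bis(benzyloxy)phenyl]-5,7-dihydroxy-4-oxochroman-3-yl]-3,7-dihydroxychroman-4-one
Conditions: HF·pyridine, pyridine/THF, 0 °C to rt
Reagents that add atoms: none
Why: Fluoride-driven cleavage of the three aryl silyl ethers and the secondary alkyl silyl ether in a buffered, slightly acidic medium, so that neither chromanone ring is opened by phenoxide or amine base.

**Step 19**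
Reactants: 27 benzyl-protected biflavanone
Product: 28 manniflavanone
Conditions: H2 (1 atm), Pd(OH)2/C, THF/MeOH, rt
Reagents that add atoms: none
Why: Catalytic hydrogenolysis of the five O-benzyl bonds under neutral conditions, which should leave the C2–O1 bonds and all four stereocentres untouched and give only toluene as by-product.

**Compound list**
1 | 2,4,6-trihydroxyacetophenone | CC(=O)c1c(O)cc(O)cc1O | starting material
2 | 1-[2,6-dihydroxy-4-(methoxymethoxy)phenyl]ethanone | CC(=O)c1c(O)cc(OCOC)cc1O | intermediate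
3 | 1-[2-(benzyloxy)-6-hydroxy-4-(methoxymethoxy)phenyl]ethanone | CC(=O)c1c(O)cc(OCOC)cc1OCc1ccccc1 | intermediate
4 | 1-[2-(allyloxy)-6-(benzyloxy)-4-(methoxymethoxy)phenyl]ethanone | CC(=O)c1c(OCC=C)cc(OCOC)cc1OCc1ccccc1 | intermediate
5 | 1-[3-allyl-6-(benzyloxy)-2-hydroxy-4-(methoxymethoxy)phenyl]ethanone | CC(=O)c1c(O)c(CC=C)c(OCOC)cc1OCc1ccccc1 | intermediate
6 | 1-[3-allyl-6-(benzyloxy)-2,4-bis(methoxymethoxy)phenyl]ethanone | CC(=O)c1c(OCOC)c(CC=C)c(OCOC)cc1OCc1ccccc1 | intermediate
7 | 3,4-bis(benzyloxy)benzaldehyde | O=Cc1ccc(OCc2ccccc2)c(OCc2ccccc2)c1 | starting material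
8 | 1-[3-allyl-6-(benzyloxy)-2,4-bis(methoxymethoxy)phenyl]-3-[3,4-bis(benzyloxy)phenyl]-3-hydroxypropan-1-one (racemic aldol adduct, not isolated) | O=C(CC(O)c1ccc(OCc2ccccc2)c(OCc2ccccc2)c1)c1c(OCOC)c(CC=C)c(OCOC)cc1OCc1ccccc1 | intermediate
9 | (E)-1-[3-allyl-6-(benzyloxy)-2,4-bis(methoxymethoxy)phenyl]-3-[3,4-bis(benzyloxy)phenyl]prop-2-en-1-one | O=C(/C=C/c1ccc(OCc2ccccc2)c(OCc2ccccc2)c1)c1c(OCOC)c(CC=C)c(OCOC)cc1OCc1ccccc1 | intermediate
10 | [(2R,3S)-3-[3,4-bis(benzyloxy)phenyl]oxiran-2-yl][3-allyl-6-(benzyloxy)-2,4-bis(methoxymethoxy)phenyl]methanone | O=C([C@@H]1O[C@H]1c1ccc(OCc2ccccc2)c(OCc2ccccc2)c1)c1c(OCOC)c(CC=C)c(OCOC)cc1OCc1ccccc1 | intermediate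
11 | [(2R,3S)-3-[3,4-bis(benzyloxy)phenyl]oxiran-2-yl][3-allyl-6-(benzyloxy)-2,4-dihydroxyphenyl]methanone (not isolated) | O=C([C@@H]1O[C@H]1c1ccc(OCc2ccccc2)c(OCc2ccccc2)c1)c1c(O)c(CC=C)c(O)cc1OCc1ccccc1 | intermediate
12 | (2R,3R)-8-allyl-5-(benzyloxy)-2-[3,4-bis(benzyloxy)phenyl]-3,7-dihydroxychroman-4-one | O=C1c2c(OCc3ccccc3)cc(O)c(CC=C)c2O[C@H](c2ccc(OCc3ccccc3)c(OCc3ccccc3)c2)[C@H]1O | intermediate
13 | (2R,3R)-8-allyl-5-(benzyloxy)-2-[3,4-bis(benzyloxy)phenyl]-3,7-bis(tert-butyldimethylsilyloxy)chroman-4-one | O=C1c2c(OCc3ccccc3)cc(O[Si](C)(C)C(C)(C)C)c(CC=C)c2O[C@H](c2ccc(OCc3ccccc3)c(OCc3ccccc3)c2)[C@H]1O[Si](C)(C)C(C)(C)C | intermediate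
14 | (2R,3R)-5-(benzyloxy)-2-[3,4-bis(benzyloxy)phenyl]-8-(2,3-dihydroxypropyl)-3,7-bis(tert-butyldimethylsilyloxy)chroman-4-one (diol epimers, not isolated) | O=C1c2c(OCc3ccccc3)cc(O[Si](C)(C)C(C)(C)C)c(CC(O)CO)c2O[C@H](c2ccc(OCc3ccccc3)c(OCc3ccccc3)c2)[C@H]1O[Si](C)(C)C(C)(C)C | intermediate
15 | 2-[(2R,3R)-5-(benzyloxy)-2-[3,4-bis(benzyloxy)phenyl]-3,7-bis(tert-butyldimethylsilyloxy)-4-oxochroman-8-yl]acetaldehyde | O=C1c2c(OCc3ccccc3)cc(O[Si](C)(C)C(C)(C)C)c(CC=O)c2O[C@H](c2ccc(OCc3ccccc3)c(OCc3ccccc3)c2)[C@H]1O[Si](C)(C)C(C)(C)C | intermediate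
16 | phloroglucinol | Oc1cc(O)cc(O)c1 | starting material
17 | 3,5-bis(tert-butyldimethylsilyloxy)phenol | Oc1cc(O[Si](C)(C)C(C)(C)C)cc(O[Si](C)(C)C(C)(C)C)c1 | intermediate
18 | 3,4-bis(benzyloxy)benzyl alcohol | OCc1ccc(OCc2ccccc2)c(OCc2ccccc2)c1 | starting material
19 | 1-{[3,4-bis(benzyloxy)benzyl]oxy}-3,5-bis(tert-butyldimethylsilyloxy)benzene | CC(C)(C)[Si](C)(C)Oc1cc(O[Si](C)(C)C(C)(C)C)cc(OCc2ccc(OCc3ccccc3)c(OCc3ccccc3)c2)c1 | intermediate
20 | 1-{[3,4-bis(benzyloxy)benzyl]oxy}-2-iodo-3,5-bis(tert-butyldimethylsilyloxy)benzene | Ic1c(OCc2ccc(OCc3ccccc3)c(OCc3ccccc3)c2)cc(O[Si](C)(C)C(C)(C)C)cc1O[Si](C)(C)C(C)(C)C | intermediate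
21 | {2-[(3,4-bis(benzyloxy)benzyl)oxy]-4,6-bis(tert-butyldimethylsilyloxy)phenyl}magnesium chloride (not isolated) | Cl[Mg]c1c(OCc2ccc(OCc3ccccc3)c(OCc3ccccc3)c2)cc(O[Si](C)(C)C(C)(C)C)cc1O[Si](C)(C)C(C)(C)C | intermediate
22 | (2R,3R)-5-(benzyloxy)-2-[3,4-bis(benzyloxy)phenyl]-3,7-bis(TBS-oxy)-8-{2-[2-(DBB-oxy)-4,6-bis(TBS-oxy)phenyl]-2-hydroxyethyl}chroman-4-one (carbinol epimers) | O=C1c2c(OCc3ccccc3)cc(O[Si](C)(C)C(C)(C)C)c(CC(O)c3c(OCc4ccc(OCc5ccccc5)c(OCc5ccccc5)c4)cc(O[Si](C)(C)C(C)(C)C)cc3O[Si](C)(C)C(C)(C)C)c2O[C@H](c2ccc(OCc3ccccc3)c(OCc3ccccc3)c2)[C@H]1O[Si](C)(C)C(C)(C)C | intermediate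
23 | (2R,3R)-5-(benzyloxy)-2-[3,4-bis(benzyloxy)phenyl]-3,7-bis(TBS-oxy)-8-{2-[2-(DBB-oxy)-4,6-bis(TBS-oxy)phenyl]-2-oxoethyl}chroman-4-one | O=C1c2c(OCc3ccccc3)cc(O[Si](C)(C)C(C)(C)C)c(CC(=O)c3c(OCc4ccc(OCc5ccccc5)c(OCc5ccccc5)c4)cc(O[Si](C)(C)C(C)(C)C)cc3O[Si](C)(C)C(C)(C)C)c2O[C@H](c2ccc(OCc3ccccc3)c(OCc3ccccc3)c2)[C@H]1O[Si](C)(C)C(C)(C)C | intermediate
24 | (2R,3R)-5-(benzyloxy)-2-[3,4-bis(benzyloxy)phenyl]-3,7-bis(TBS-oxy)-8-{1-diazo-2-[2-(DBB-oxy)-4,6-bis(TBS-oxy)phenyl]-2-oxoethyl}chroman-4-one | O=C1c2c(OCc3ccccc3)cc(O[Si](C)(C)C(C)(C)C)c(C(=[N+]=[N-])C(=O)c3c(OCc4ccc(OCc5ccccc5)c(OCc5ccccc5)c4)cc(O[Si](C)(C)C(C)(C)C)cc3O[Si](C)(C)C(C)(C)C)c2O[C@H](c2ccc(OCc3ccccc3)c(OCc3ccccc3)c2)[C@H]1O[Si](C)(C)C(C)(C)C | intermediate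
25 | (2R,3R)-5-(benzyloxy)-2-[3,4-bis(benzyloxy)phenyl]-8-[(2R,3R)-2-[3,4-bis(benzyloxy)phenyl]-5,7-bis(TBS-oxy)-4-oxochroman-3-yl]-3,7-bis(TBS-oxy)chroman-4-one (new ring 2,3-cis, not isolated) | O=C1c2c(OCc3ccccc3)cc(O[Si](C)(C)C(C)(C)C)c([C@H]3C(=O)c4c(O[Si](C)(C)C(C)(C)C)cc(O[Si](C)(C)C(C)(C)C)cc4O[C@H]3c3ccc(OCc4ccccc4)c(OCc4ccccc4)c3)c2O[C@H](c2ccc(OCc3ccccc3)c(OCc3ccccc3)c2)[C@H]1O[Si](C)(C)C(C)(C)C | intermediate
26 | (2R,3R)-5-(benzyloxy)-2-[3,4-bis(benzyloxy)phenyl]-8-[(2R,3S)-2-[3,4-bis(benzyloxy)phenyl]-5,7-bis(TBS-oxy)-4-oxochroman-3-yl]-3,7-bis(TBS-oxy)chroman-4-one (new ring 2,3-trans) | O=C1c2c(OCc3ccccc3)cc(O[Si](C)(C)C(C)(C)C)c([C@@H]3C(=O)c4c(O[Si](C)(C)C(C)(C)C)cc(O[Si](C)(C)C(C)(C)C)cc4O[C@H]3c3ccc(OCc4ccccc4)c(OCc4ccccc4)c3)c2O[C@H](c2ccc(OCc3ccccc3)c(OCc3ccccc3)c2)[C@H]1O[Si](C)(C)C(C)(C)C | intermediate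
27 | (2R,3R)-5-(benzyloxy)-2-[3,4-bis(benzyloxy)phenyl]-8-[(2R,3S)-2-[3,4-bis(benzyloxy)phenyl]-5,7-dihydroxy-4-oxochroman-3-yl]-3,7-dihydroxychroman-4-one | O=C1c2c(OCc3ccccc3)cc(O)c([C@@H]3C(=O)c4c(O)cc(O)cc4O[C@H]3c3ccc(OCc4ccccc4)c(OCc4ccccc4)c3)c2O[C@H](c2ccc(OCc3ccccc3)c(OCc3ccccc3)c2)[C@H]1O | intermediate
28 | manniflavanone, (2R,3R)-2-(3,4-dihydroxyphenyl)-8-[(2R,3S)-2-(3,4-dihydroxyphenyl)-5,7-dihydroxy-4-oxochroman-3-yl]-3,5,7-trihydroxychroman-4-one | O=C1c2c(O)cc(O)c([C@@H]3C(=O)c4c(O)cc(O)cc4O[C@H]3c3ccc(O)c(O)c3)c2O[C@H](c2ccc(O)c(O)c2)[C@H]1O | target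

**Step count and risks**
Total steps: 19. Longest linear sequence: 16 steps (steps 1–10 and 14–19); steps 11–13 form the ring A branch.

Step 17 (key step). What may go wrong: the carbene may be captured by the lone pair of the ortho ether oxygen (five-membered oxonium ylide, then a 1,2-benzyl shift to a benzofuran-3-one), or it may undergo Wolff rearrangement. The facial preference of the catalyst may also oppose the bias of the chiral taxifolin unit, so that C2 forms with poor selectivity. The fallback is the classical deoxybenzoin route to 3-arylflavanones and sets out from 23. Oxidative removal of the electron-rich DBB group with 2,3-dichloro-5,6-dicyano-1,4-benzoquinone (CH2Cl2/pH 7 buffer, 0 °C) should give the 2-hydroxydeoxybenzoin F1. Condensation of F1 with aldehyde 7 (piperidine, toluene, 4 Å molecular sieves, 60 °C; Knoevenagel condensation, then oxa-Michael closure under thermodynamic control) should give the 2,3-trans flavanone as 26 together with its (2S,3R)-flavanone diastereomer F2, which chromatography removes. The route is rejoined at 26.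

Step 14. What may go wrong: the hindered aryl Grignard reagent may act as a base and enolise the arylacetaldehyde (returning the de-iodinated arene), or it may attack the C4 ketone. The fallback uses a non-basic, aldehyde-selective organometal and sets out from 20 and 15. Under Nozaki–Hiyama–Kishi conditions (CrCl2 in excess, divalent chromium; NiCl2 as catalyst, divalent nickel; DMF, rt) the iodide should be converted in the flask into the arylchromium dichloride F3, which adds to the aldehyde of 15 without enolising it and gives carbinol 22 after aqueous work-up. The route is rejoined at 22.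

Step 7. What may go wrong: oxygen transfer to the twisted 2',6'-disubstituted enone inside the peptide catalyst may be slow and poorly face-selective. The fallback replaces catalyst control by resolution and sets out from 9. H2O2/NaOH in MeOH/THF (Weitz–Scheffer epoxidation) should give the racemic trans-epoxide, that is 10 together with its (2S,3R)-epoxide enantiomer F4. HCl in MeOH/THF converts the pair into 12 and its (2S,3S)-dihydroflavonol enantiomer F5, and preparative HPLC on a chiral stationary phase delivers 12. The route is rejoined at 12.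

**Further compounds**
F1 | step 17 | (2R,3R)-5-(benzyloxy)-2-[3,4-bis(benzyloxy)phenyl]-3,7-bis(TBS-oxy)-8-{2-[2-hydroxy-4,6-bis(TBS-oxy)phenyl]-2-oxoethyl}chroman-4-one | O=C1c2c(OCc3ccccc3)cc(O[Si](C)(C)C(C)(C)C)c(CC(=O)c3c(O)cc(O[Si](C)(C)C(C)(C)C)cc3O[Si](C)(C)C(C)(C)C)c2O[C@H](c2ccc(OCc3ccccc3)c(OCc3ccccc3)c2)[C@H]1O[Si](C)(C)C(C)(C)C
F2 | step 17 | (2R,3R)-5-(benzyloxy)-2-[3,4-bis(benzyloxy)phenyl]-8-[(2S,3R)-2-[3,4-bis(benzyloxy)phenyl]-5,7-bis(TBS-oxy)-4-oxochroman-3-yl]-3,7-bis(TBS-oxy)chroman-4-one | O=C1c2c(OCc3ccccc3)cc(O[Si](C)(C)C(C)(C)C)c([C@H]3C(=O)c4c(O[Si](C)(C)C(C)(C)C)cc(O[Si](C)(C)C(C)(C)C)cc4O[C@@H]3c3ccc(OCc4ccccc4)c(OCc4ccccc4)c3)c2O[C@H](c2ccc(OCc3ccccc3)c(OCc3ccccc3)c2)[C@H]1O[Si](C)(C)C(C)(C)C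
F3 | step 14 | {2-[(3,4-bis(benzyloxy)benzyl)oxy]-4,6-bis(tert-butyldimethylsilyloxy)phenyl}chromium dichloride | Cl[Cr](Cl)c1c(OCc2ccc(OCc3ccccc3)c(OCc3ccccc3)c2)cc(O[Si](C)(C)C(C)(C)C)cc1O[Si](C)(C)C(C)(C)C
F4 | step 7 | [(2S,3R)-3-[3,4-bis(benzyloxy)phenyl]oxiran-2-yl][3-allyl-6-(benzyloxy)-2,4-bis(methoxymethoxy)phenyl]methanone | O=C([C@H]1O[C@@H]1c1ccc(OCc2ccccc2)c(OCc2ccccc2)c1)c1c(OCOC)c(CC=C)c(OCOC)cc1OCc1ccccc1
F5 | step 7 | (2S,3S)-8-allyl-5-(benzyloxy)-2-[3,4-bis(benzyloxy)phenyl]-3,7-dihydroxychroman-4-one | O=C1c2c(OCc3ccccc3)cc(O)c(CC=C)c2O[C@@H](c2ccc(OCc3ccccc3)c(OCc3ccccc3)c2)[C@@H]1O
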